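## Analysis of the target

The target is a 3',8''-linked flavanone–flavone dimer with six rings. The flavanone half has ring A (C4a to C8a, a chelated hydroxyl on C5 and the only methyl ether on C7), the dihydropyranone ring C (O1, C2, C3, C4) and ring B (C1' to C6', hydroxyl on C4'). The flavone half has ring D (C4a'' to C8a'', hydroxyls on C5'' and C7''), the pyranone ring F (O1'', C2'' to C4'') and ring E (C1''' to C6'''), a 4-hydroxyphenyl group on C2''. The only stereocentre is C2, of S configuration (O1 > C1' > C3 > H), so no relative stereochemistry has to be set; the C3'–C8'' axis has three ortho substituents but carries no specified configuration. C2 is a benzylic ether carbon β to the C4 ketone and epimerises by retro-oxa-Michael opening to the 2'-hydroxychalcone under base or hot acid, and the five free phenols are oxidisable, so C2 should be made late and the end-game must avoid base. Three things make the synthesis hard: the biaryl bond joins two electron-rich, ortho-substituted carbons; the three oxygens of ring D must be told apart so that ring F closes onto the one next to C8'' (8-aryl, not 6-aryl flavone); and one methyl ether among six oxygens must survive deprotection. The plan rests on the fact that C8'' lies between the oxygen-bearing carbons C8a'' and C7'', with the third oxygen on C5'' para to it, so ring D is a 2-arylphloroglucinol. A cyclobutenone–ynol ether benzannulation writes exactly this pattern around an alkyne carbon, so ring D can be grown on an alkyne already bonded to C3' of ring B.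

## Retrosynthetic reasoning

**26 to 25.** No skeletal bond is cut; the five hydroxyls are masked. Benzyl ethers sit on the C4', C7'', C4''' and C5 oxygens and an ethyl ether on the C5'' oxygen. The ethyl group is not a free choice: it comes from 7 and is what marks the C5'' oxygen as different from the other two oxygens of ring D. It lies peri to the C4'' carbonyl, where a boron Lewis acid can cleave it through a chelate, while the C7 methyl ether has no such neighbour. The forward step must free five oxygens without touching the C7 methyl ether or C2.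

**25 to 20 and 24.** The C2–C1' bond is cut. This bond joins the two halves at the only stereocentre, so cutting it makes the route convergent and puts the creation of C2 in the penultimate step, after every basic operation. Cutting O1–C2 instead would lead to a chalcone and an asymmetric oxa-Michael closure, a less dependable way to set C2. The forward reaction must transfer the aryl group of 20 to one enantioface of C2 of 24 and leave the 2-aryl enone of ring F in 20 alone.

**24 to 22 to 21.** Ring C is opened at O1–C2 and C2–C3, C2 being a one-carbon unit from an amide acetal. Compound 21 is symmetric, so monobenzylation has a single outcome, and the remaining chelated hydroxyl becomes O1. The benzyl group on the C5 oxygen keeps a chelating phenol away from the cationic palladium catalyst.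

**20 to 19.** The C1'–B bond is traced back to a C1'–Cl bond. Chlorine, para to the C4' oxygen, is inert to the amide bases, heat, fluoride, Lewis acid and enolate chemistry of steps 1 to 9, yet a bulky phosphine lets palladium insert into it when the boron is needed.

**19 to 18 to 16 and 17.** Ring F is cut at O1''–C2'' (cyclodehydration) and C2''–C3'' (enolate aroylation). This is conventional chemistry; the ring oxygen is the hydroxyl that is hydrogen-bonded to the acetyl group in 16.

**16 to 15 to 13.** The benzyl group on the C7'' oxygen and the C4a''–C4'' bond are removed. Compound 13 has a mirror plane through C8'' and C5'', so its two free ring carbons are equivalent and acetylation cannot give isomers. Once the acetyl group is in place the two hydroxyls differ: the chelated one becomes O1'' and the free one is benzylated. The ethoxy group blocks the third oxygen from ever becoming O1''.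

**13 to 12.** The silyl ether is cleaved to reveal the symmetry; silicon was only needed to carry the ynol ether.

**12 to 6 and 7.** Ring D is taken apart into the four carbons of 7 and the two alkyne carbons of 6. The [2+2] step forms C8''–C8a'' and C6''–C7'', and the electrocyclisation forms C4a''–C8a''. The last bond joins the same two carbons that are bonded as C1–C4 in 7; that bond opens at the start, so the net change is insertion of the alkyne between C1 and C2 of 7. Because 13 is symmetric, the labels C8a''/C7'' and C4a''/C6'' can be exchanged without consequence. The cut is made here and not at C3'–C8'' because a cross-coupling would have to join two ortho-disubstituted, electron-rich carbons. In 6 the future biaryl bond already exists as an unhindered aryl–alkyne bond, and the three oxygens arrive differentiated as hydroxyl, silyl ether and ethyl ether. The forward reaction must control the regiochemistry of the ketene–alkyne cycloaddition.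

**6 to 3 to 2 to 1.** The ynol ether comes from the terminal alkyne 3 by oxygen transfer to its acetylide 4 and O-silylation of the ynolate 5; the alkyne comes from aldehyde 2 by one-carbon homologation, and 2 from 1 by benzylation. An ester homologation through a dibromomethyl carbenoid would be one step shorter but needs excess alkyllithium, which endangers the aryl chloride and the benzylic protons; the acetylide route uses only amide bases.

## Alternatives that were turned down

**Alternative 1:** The disconnection is the C2''=C3'' bond of ring F. In the forward step the acyl phosphorane A2, which carries the 4-benzyloxybenzoate on the C8a'' oxygen, is heated so that the ylide carbon C3'' attacks the ester carbonyl C2'' with loss of the phosphine oxide, closing ring F to the tetrabenzylated 8-aryl flavone A1.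
- For: the closure is neutral, and the position of the ester fixes which oxygen becomes O1''. A1 is protected by benzyl groups only, so its final deprotection is easier than that of the chosen route with its C5'' ethyl ether; on this point the alternative is stronger.
- Against: an ester carbonyl is a poor partner for a stabilised ylide, so long heating is needed, during which the aroyl group can migrate to the ylide carbon. A2 requires an α-halo ketone, a phosphonium salt and esterification of the most hindered hydroxyl of ring D. Above all, the step concerns ring F, the easy ring, and says nothing about the C3'–C8'' bond or about how the ring D oxygens come to be differentiated.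
- Comparison: it spends at least two more steps on ring F than enolate aroylation and cyclodehydration and leaves the real problems open. The chosen strategy pays for its ethyl group with a harder last step but settles the biaryl bond and the oxygen pattern in one operation.

**Alternative 2:** The disconnection is C4–C4a of ring C. In the forward step the (3S)-3-aryl-3-(3,5-dimethoxyphenoxy)propanoic acid A4 is activated as a mixed anhydride with a perfluorinated acid anhydride and acylates the ortho carbon of its own phenoxy ring, closing ring C to the (2S)-5,7-dimethoxyflavanone A3 with C2 untouched.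
- For: the phenoxy ring is symmetric and very nucleophilic, so there is one site and the closure is mild. C2 can be set by classical means (asymmetric reduction of a β-keto ester, then etherification with inversion) rather than by catalytic arylation of an electron-rich chromone; on the precedent for the stereo-defining reaction the alternative is at least as strong.
- Against: C2 in A4 is a benzylic carbon with an aryloxy leaving group and a para-alkoxy group on ring B, an arrangement that ionises under the acidic acylation and in the etherification before it, so enantiopurity is at risk twice. A3 has methyl ethers on both C5 and C7, so a chelation-controlled mono-demethylation is still needed. The complete flavone must be carried through four or five linear steps to reach A4, and the biaryl bond is again not addressed.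
- Comparison: it is longer on the most valuable intermediate and less convergent. The chosen route joins 20 and 24 in one step and, in place of a classical stereo-defining reaction, offers a C2–O1 bond that is never a leaving group before the last step.

**Alternative 3:** The disconnection removes three bonds of ring F at once: C4a''–C4'', C4''–C3'' and O1''–C2''. In the forward step the iodoresorcinol A6 and the aryl alkyne A7 are joined in a carbonylative Sonogashira coupling with a palladium–phosphine catalyst and an amine base. The resulting ynone A8 closes 6-endo through the C8a'' oxygen to the 8-aryl-7-hydroxyflavone A5, which carries a ring B aldehyde.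
- For: it is convergent and builds ring F in one flask, against three steps in the chosen route; on step economy for ring F it is stronger. The aldehyde of A5 is ready for the construction of ring C.
- Against: the iodine of A6 is flanked by a hydroxyl and a benzyloxy group on an electron-rich ring, so oxidative addition is slow and direct alkynylation without carbonylation competes, leading to a benzofuran. A8 can close 5-exo to an aurone. Two free phenols and a free aldehyde are exposed to palladium and amine. The aldehyde leads to ring C through a chalcone, whose asymmetric cyclisation is the least dependable way to set C2. A6 already contains the C3'–C8'' bond, which would have to come from a hindered coupling.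
- Comparison: it shortens the easy part and leaves the hard part. The chosen strategy is longer at ring F but makes the biaryl motif and the C2 stereocentre by reactions whose selectivity is set by mechanism and catalyst.

Key step: step 4

Assumption: the target string defines no configuration for the C3'–C8'' axis, so it is treated as unspecified; 1, 7, 17 and 21 and the (R) pyridine–oxazoline ligand are taken as purchasable.

## Route

Step 1
Reactants: 1 5-chloro-2-hydroxybenzaldehyde
Product: 2 2-(benzyloxy)-5-chlorobenzaldehyde
Conditions: BnBr, K2CO3, DMF, 25 → 60 °C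
Reagents that add atoms: benzyl bromide, BrCc1ccccc1
Why: Williamson ether synthesis on an acidic salicylaldehyde phenol; the benzyl ether should last through every step up to the final Lewis acid cleavage.

Step 2
Reactants: 2 2-(benzyloxy)-5-chlorobenzaldehyde
Product: 3 1-(benzyloxy)-4-chloro-2-ethynylbenzene
Conditions: dimethyl (1-diazo-2-oxopropyl)phosphonate, K2CO3, MeOH, 0 → 25 °C
Reagents that add atoms: dimethyl (1-diazo-2-oxopropyl)phosphonate, COP(=O)(OC)C(=[N+]=[N-])C(C)=O
Why: Ohira–Bestmann homologation: methanolysis of the acetyl group frees the diazomethylphosphonate anion, which olefinates the aldehyde, loses N2 and gives the terminal alkyne by 1,2-hydrogen shift; carbonate in methanol leaves the aryl chloride and benzyl ether alone.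

Step 3
Reactants: 3 1-(benzyloxy)-4-chloro-2-ethynylbenzene
Product: 6 (2-benzyloxy-5-chlorophenyl)ethynyl triisopropylsilyl ether, via lithium acetylide 4 (not isolated), via lithium ynolate 5 (not isolated)
Conditions: LiN(SiMe3)2, THF, −78 °C; LiOOt-Bu (from t-BuOOH and LiN(SiMe3)2), −78 → 0 °C; then i-Pr3SiOTf, −78 → 0 °C
Reagents that add atoms: tert-butyl hydroperoxide, CC(C)(C)OO; triisopropylsilyl trifluoromethanesulfonate, CC(C)[Si](OS(=O)(=O)C(F)(F)F)(C(C)C)C(C)C
Why: Known oxidation of a lithium acetylide by a lithium alkyl peroxide: electrophilic oxygen transfer to the acetylide carbon of 4 gives ynolate 5, which the hard, bulky silyl triflate silylates on oxygen; only amide bases are present, so the aryl chloride and the benzylic protons are not at risk.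

Step 4
Reactants: 6 (2-benzyloxy-5-chlorophenyl)ethynyl triisopropylsilyl ether; 7 3-ethoxycyclobut-2-en-1-one
Product: 12 2-(2-benzyloxy-5-chlorophenyl)-5-ethoxy-3-(triisopropylsilyloxy)phenol, via ethoxyvinylketene 8 (not isolated), via vinylcyclobutenone 9 (not isolated), via dienylketene 10 (not isolated), via cyclohexadienone 11 (not isolated)
Conditions: PhMe, 90 → 120 °C, sealed vessel, 7 in excess
Reagents that add atoms: none
Why: Danheiser benzannulation of a cyclobutenone with a siloxyalkyne, a known reaction class used here with a 3-alkoxycyclobutenone and an aryl siloxyalkyne. Heating opens 7 by reversible 4π electrocyclic cleavage of its C1–C4 bond to the ethoxyvinylketene 8. The ketene carbonyl carbon, the electrophilic end, bonds to the aryl-bearing alkyne carbon, which is the nucleophilic β-carbon of the silyl ynol ether, while the oxygen-bearing alkyne carbon bonds to the ketene α-carbon; this [2+2] cycloaddition gives 9 and forms C8''–C8a'' and C6''–C7''. A second 4π opening of 9 gives the dienylketene 10, and ring D is closed by a thermal disrotatory 6π electrocyclisation (six-membered, bond C4a''–C8a'') to the dienone 11, which tautomerises irreversibly to phenol 12. Both ring openings are reversible and only the isomer of 10 with ketene and ethoxyvinyl group cis can close, so aromatisation draws the sequence forward. No stereocentre is created, because the sp3 carbons of 9 and 11 are lost on the way to the arene. The selectivity required is regiochemical, in the cycloaddition, and the polarisation of the O-silyl ynol ether secures it by placing the aryl group between the new hydroxyl and the siloxy group; the aryl chloride and benzyl ether are inert to heat.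

Step 5
Reactants: 12 2-(2-benzyloxy-5-chlorophenyl)-5-ethoxy-3-(triisopropylsilyloxy)phenol
Product: 13 2-(2-benzyloxy-5-chlorophenyl)-5-ethoxybenzene-1,3-diol
Conditions: Bu4NF, AcOH, THF, 0 °C
Reagents that add atoms: none
Why: Fluoride cleavage of an aryl silyl ether, buffered to protect the electron-rich resorcinol; the product has a mirror plane through C8'' and C5'', so its two free ring positions are equivalent.

Step 6
Reactants: 13 2-(2-benzyloxy-5-chlorophenyl)-5-ethoxybenzene-1,3-diol
Product: 15 1-[3-(2-benzyloxy-5-chlorophenyl)-6-ethoxy-2,4-dihydroxyphenyl]ethan-1-one, via ketiminium chloride 14 (not isolated)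
Conditions: MeCN, ZnCl2, HCl (g), Et2O, 0 °C; then H2O, 100 °C
Reagents that add atoms: acetonitrile, CC#N; water, O
Why: Houben–Hoesch acylation: the activated nitrile attacks the phloroglucinol-type ring D at its only kind of free carbon, the iminium salt 14 deactivates the ring against a second attack and is hydrolysed to the ketone; ring B, a chloro alkoxybenzene, is far too unreactive to compete.

Step 7
Reactants: 15 1-[3-(2-benzyloxy-5-chlorophenyl)-6-ethoxy-2,4-dihydroxyphenyl]ethan-1-one
Product: 16 1-[4-benzyloxy-3-(2-benzyloxy-5-chlorophenyl)-6-ethoxy-2-hydroxyphenyl]ethan-1-one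
Conditions: BnBr (1.05 equiv), K2CO3, acetone, 56 °C
Reagents that add atoms: benzyl bromide, BrCc1ccccc1
Why: Williamson etherification selective for the hydroxyl para to the acetyl group, which is more acidic and not hydrogen-bonded, while the ortho hydroxyl is held in a chelate with the ketone; this fixes which oxygen becomes O1''.

Step 8
Reactants: 16 1-[4-benzyloxy-3-(2-benzyloxy-5-chlorophenyl)-6-ethoxy-2-hydroxyphenyl]ethan-1-one; 17 4-(benzyloxy)benzoyl chloride
Product: 18 1-[4-benzyloxy-3-(2-benzyloxy-5-chlorophenyl)-6-ethoxy-2-hydroxyphenyl]-3-(4-benzyloxyphenyl)propane-1,3-dione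
Conditions: LiN(SiMe3)2 (4 equiv), THF, −78 °C; then 17, −78 → 25 °C; aq. NH4Cl
Reagents that add atoms: none
Why: Direct form of the Baker–Venkataraman diketone synthesis: excess amide base removes the phenol proton and an acetyl proton of 16 and the carbon nucleophile is aroylated by 17, forming C2''–C3''; any O-aroylated material is carried to the same diketone by base-induced acyl migration, so the hindered phenol needs no separate esterification.

Step 9
Reactants: 18 1-[4-benzyloxy-3-(2-benzyloxy-5-chlorophenyl)-6-ethoxy-2-hydroxyphenyl]-3-(4-benzyloxyphenyl)propane-1,3-dione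
Product: 19 7-benzyloxy-8-(2-benzyloxy-5-chlorophenyl)-2-(4-benzyloxyphenyl)-5-ethoxy-4H-chromen-4-one
Conditions: TsOH·H2O (cat.), PhMe, 110 °C, Dean–Stark
Reagents that add atoms: none
Why: Acid-catalysed cyclodehydration of an o-hydroxyaryl 1,3-diketone (6-exo-trig attack of the phenol on the distal carbonyl, then loss of water) closes ring F at O1''–C2''; aryl benzyl and ethyl ethers are stable to catalytic sulfonic acid.

Step 10
Reactants: 19 7-benzyloxy-8-(2-benzyloxy-5-chlorophenyl)-2-(4-benzyloxyphenyl)-5-ethoxy-4H-chromen-4-one
Product: 20 [4-benzyloxy-3-(7-benzyloxy-2-(4-benzyloxyphenyl)-5-ethoxy-4-oxo-4H-chromen-8-yl)phenyl]boronic acid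
Conditions: B2(OH)4, Pd(OAc)2 (cat.), XPhos, KOAc, EtOH/THF, 80 °C
Reagents that add atoms: tetrahydroxydiboron, OB(O)B(O)O
Why: Miyaura-type borylation of an aryl chloride: the bulky dialkylbiarylphosphine lets zerovalent palladium insert into the electron-rich C–Cl bond, and acetate-assisted transmetalation with the diboron gives the boronic acid directly; the flavone and the ethers are spectators.

Step 11
Reactants: 21 2',6'-dihydroxy-4'-methoxyacetophenone
Product: 22 1-(2-benzyloxy-6-hydroxy-4-methoxyphenyl)ethan-1-one
Conditions: BnBr (1.0 equiv), K2CO3, acetone, 56 °C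
Reagents that add atoms: benzyl bromide, BrCc1ccccc1
Why: Williamson mono-etherification of a symmetric diol; after the first benzylation the remaining hydroxyl is locked in a chelate with the ketone and should react far more slowly.

Step 12
Reactants: 22 1-(2-benzyloxy-6-hydroxy-4-methoxyphenyl)ethan-1-one
Product: 24 5-benzyloxy-7-methoxy-4H-chromen-4-one, via enaminone 23 (not isolated)
Conditions: Me2NCH(OMe)2, PhMe, 100 °C; then conc. HCl, CH2Cl2, 40 °C
Reagents that add atoms: N,N-dimethylformamide dimethyl acetal, COC(OC)N(C)C
Why: Enaminone route to chromones: condensation of the methyl ketone with the amide acetal supplies C2, and acid promotes conjugate addition of the phenol with loss of dimethylamine.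

Step 13
Reactants: 20 [4-benzyloxy-3-(7-benzyloxy-2-(4-benzyloxyphenyl)-5-ethoxy-4-oxo-4H-chromen-8-yl)phenyl]boronic acid; 24 5-benzyloxy-7-methoxy-4H-chromen-4-one
Product: 25 (2S)-5-benzyloxy-2-[4-benzyloxy-3-(7-benzyloxy-2-(4-benzyloxyphenyl)-5-ethoxy-4-oxo-4H-chromen-8-yl)phenyl]-7-methoxychroman-4-one
Conditions: Pd(OCOCF3)2 (10 mol %), (R)-t-BuPyOx [(R)-4-tert-butyl-2-(pyridin-2-yl)-4,5-dihydrooxazole] (12 mol %), NH4PF6, H2O, ClCH2CH2Cl, 60 °C, 24 in excess
Reagents that add atoms: none
Why: Enantioselective conjugate addition of an arylboronic acid to a chromone under cationic divalent palladium with a chiral pyridine–oxazoline ligand, a known flavanone synthesis: transmetalation, enantio-determining insertion of the C2=C3 bond of 24 into the aryl–palladium bond, and protonolysis of the palladium enolate. The tert-butyl group of the ligand blocks one quadrant so that the enone binds through one face; by the facial model known for cyclic enones the (R) ligand should place the aryl group so that C2 is S, which would be checked on a model boronic acid first. The 2-aryl enone of ring F in 20 is a much poorer acceptor than the unsubstituted C2=C3 bond of 24, so the flavone should not be attacked.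

Step 14
Reactants: 25 (2S)-5-benzyloxy-2-[4-benzyloxy-3-(7-benzyloxy-2-(4-benzyloxyphenyl)-5-ethoxy-4-oxo-4H-chromen-8-yl)phenyl]-7-methoxychroman-4-one
Product: 26 (2S)-2-[3-(5,7-dihydroxy-2-(4-hydroxyphenyl)-4-oxo-4H-chromen-8-yl)-4-hydroxyphenyl]-5-hydroxy-7-methoxychroman-4-one
Conditions: BCl3, C6HMe5, CH2Cl2, −78 → 20 °C; MeOH quench
Reagents that add atoms: none
Why: Lewis acid ether cleavage: the four benzyl ethers ionise at low temperature with pentamethylbenzene trapping the benzyl cations, and on warming the ethyl ether on C5'' is cleaved through the six-membered boron chelate with the C4'' carbonyl. The C7 methyl ether has no carbonyl neighbour to chelate and should remain, and the absence of base keeps C2 from epimerising through the chalcone.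

## Compound list

1 | 5-chloro-2-hydroxybenzaldehyde | O=Cc1cc(Cl)ccc1O | starting material
2 | 2-(benzyloxy)-5-chlorobenzaldehyde | O=Cc1cc(Cl)ccc1OCc1ccccc1 | intermediate
3 | 1-(benzyloxy)-4-chloro-2-ethynylbenzene | C#Cc1cc(Cl)ccc1OCc1ccccc1 | intermediate
4 | lithium (2-benzyloxy-5-chlorophenyl)acetylide | [Li+].[C-]#Cc1cc(Cl)ccc1OCc1ccccc1 | intermediate (not isolated)
5 | lithium 2-(2-benzyloxy-5-chlorophenyl)ethynolate | [Li+].[O-]C#Cc1cc(Cl)ccc1OCc1ccccc1 | intermediate (not isolated)
6 | (2-benzyloxy-5-chlorophenyl)ethynyl triisopropylsilyl ether | CC(C)[Si](OC#Cc1cc(Cl)ccc1OCc1ccccc1)(C(C)C)C(C)C | intermediate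
7 | 3-ethoxycyclobut-2-en-1-one | CCOC1=CC(=O)C1 | starting material
8 | 3-ethoxybuta-1,3-dien-1-one | CCOC(=C)C=C=O | intermediate (not isolated)
9 | 2-(2-benzyloxy-5-chlorophenyl)-4-(1-ethoxyethenyl)-3-(triisopropylsilyloxy)cyclobut-2-en-1-one (racemic) | CCOC(=C)C1C(=O)C(c2cc(Cl)ccc2OCc2ccccc2)=C1O[Si](C(C)C)(C(C)C)C(C)C | intermediate (not isolated)
10 | (3E)-2-(2-benzyloxy-5-chlorophenyl)-5-ethoxy-3-(triisopropylsilyloxy)hexa-1,3,5-trien-1-one | CCOC(=C)/C=C(O[Si](C(C)C)(C(C)C)C(C)C)\C(=C=O)c1cc(Cl)ccc1OCc1ccccc1 | intermediate (not isolated)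
11 | 2-(2-benzyloxy-5-chlorophenyl)-5-ethoxy-3-(triisopropylsilyloxy)cyclohexa-2,4-dien-1-one | CCOC1=CC(O[Si](C(C)C)(C(C)C)C(C)C)=C(c2cc(Cl)ccc2OCc2ccccc2)C(=O)C1 | intermediate (not isolated)
12 | 2-(2-benzyloxy-5-chlorophenyl)-5-ethoxy-3-(triisopropylsilyloxy)phenol | CCOc1cc(O)c(-c2cc(Cl)ccc2OCc2ccccc2)c(O[Si](C(C)C)(C(C)C)C(C)C)c1 | intermediate
13 | 2-(2-benzyloxy-5-chlorophenyl)-5-ethoxybenzene-1,3-diol | CCOc1cc(O)c(-c2cc(Cl)ccc2OCc2ccccc2)c(O)c1 | intermediate
14 | 1-[3-(2-benzyloxy-5-chlorophenyl)-6-ethoxy-2,4-dihydroxyphenyl]ethan-1-iminium chloride | CC(=[NH2+])c1c(O)c(-c2cc(Cl)ccc2OCc2ccccc2)c(O)cc1OCC.[Cl-] | intermediate (not isolated)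
15 | 1-[3-(2-benzyloxy-5-chlorophenyl)-6-ethoxy-2,4-dihydroxyphenyl]ethan-1-one | CC(=O)c1c(O)c(-c2cc(Cl)ccc2OCc2ccccc2)c(O)cc1OCC | intermediate
16 | 1-[4-benzyloxy-3-(2-benzyloxy-5-chlorophenyl)-6-ethoxy-2-hydroxyphenyl]ethan-1-one | CC(=O)c1c(O)c(-c2cc(Cl)ccc2OCc2ccccc2)c(OCc2ccccc2)cc1OCC | intermediate
17 | 4-(benzyloxy)benzoyl chloride | O=C(Cl)c1ccc(OCc2ccccc2)cc1 | starting material
18 | 1-[4-benzyloxy-3-(2-benzyloxy-5-chlorophenyl)-6-ethoxy-2-hydroxyphenyl]-3-(4-benzyloxyphenyl)propane-1,3-dione | CCOc1cc(OCc2ccccc2)c(-c2cc(Cl)ccc2OCc2ccccc2)c(O)c1C(=O)CC(=O)c1ccc(OCc2ccccc2)cc1 | intermediate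
19 | 7-benzyloxy-8-(2-benzyloxy-5-chlorophenyl)-2-(4-benzyloxyphenyl)-5-ethoxy-4H-chromen-4-one | CCOc1cc(OCc2ccccc2)c(-c2cc(Cl)ccc2OCc2ccccc2)c2oc(-c3ccc(OCc4ccccc4)cc3)cc(=O)c12 | intermediate
20 | [4-benzyloxy-3-(7-benzyloxy-2-(4-benzyloxyphenyl)-5-ethoxy-4-oxo-4H-chromen-8-yl)phenyl]boronic acid | CCOc1cc(OCc2ccccc2)c(-c2cc(B(O)O)ccc2OCc2ccccc2)c2oc(-c3ccc(OCc4ccccc4)cc3)cc(=O)c12 | intermediate
21 | 2',6'-dihydroxy-4'-methoxyacetophenone | COc1cc(O)c(C(C)=O)c(O)c1 | starting material
22 | 1-(2-benzyloxy-6-hydroxy-4-methoxyphenyl)ethan-1-one | COc1cc(O)c(C(C)=O)c(OCc2ccccc2)c1 | intermediate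
23 | (E)-1-(2-benzyloxy-6-hydroxy-4-methoxyphenyl)-3-(dimethylamino)prop-2-en-1-one | COc1cc(O)c(C(=O)/C=C/N(C)C)c(OCc2ccccc2)c1 | intermediate (not isolated)
24 | 5-benzyloxy-7-methoxy-4H-chromen-4-one | COc1cc(OCc2ccccc2)c2c(=O)ccoc2c1 | intermediate
25 | (2S)-5-benzyloxy-2-[4-benzyloxy-3-(7-benzyloxy-2-(4-benzyloxyphenyl)-5-ethoxy-4-oxo-4H-chromen-8-yl)phenyl]-7-methoxychroman-4-one | COc1cc(OCc2ccccc2)c2c(c1)O[C@H](c1ccc(OCc3ccccc3)c(-c3c(OCc4ccccc4)cc(OCC)c4c(=O)cc(-c5ccc(OCc6ccccc6)cc5)oc34)c1)CC2=O | intermediate
26 | (2S)-2-[3-(5,7-dihydroxy-2-(4-hydroxyphenyl)-4-oxo-4H-chromen-8-yl)-4-hydroxyphenyl]-5-hydroxy-7-methoxychroman-4-one (CNP0107492.1) | COc1cc(O)c2c(c1)O[C@H](c1ccc(O)c(-c3c(O)cc(O)c4c(=O)cc(-c5ccc(O)cc5)oc34)c1)CC2=O | target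

## Step count and least certain steps

Total: 14 steps. Longest linear sequence: 12 steps (steps 1 to 10, 13 and 14); the ring A branch is 2 steps (11 and 12).

**Step 4 (key step).** The alkoxy group stabilises 7 as a vinylogous ester, so its electrocyclic opening may need temperatures at which the siloxyalkyne is lost by 1,3-silyl shift to a silylketene. The vinylketene may also dimerise or acylate the product phenol. Reversed regiochemistry in the cycloaddition is the less likely failure.
Fallback, from 2 back to 13, by cross-coupling in place of benzannulation (it accepts the hindered coupling, but between simple rings):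
- Acid-catalysed Dakin oxidation of 2 (H2O2, cat. H2SO4, MeOH) should give 2-(benzyloxy)-5-chlorophenol F1, and triflation (Tf2O, pyridine) 2-(benzyloxy)-5-chlorophenyl trifluoromethanesulfonate F2.
- Ring D would come from phloroglucinol: mono-ethylation (EtOH, HCl) to 5-ethoxybenzene-1,3-diol F3, then MOMCl and i-Pr2NEt to 1-ethoxy-3,5-bis(methoxymethoxy)benzene F4.
- Directed lithiation between the two acetal oxygens (n-BuLi, THF, 0 °C) and ZnCl2 should give [4-ethoxy-2,6-bis(methoxymethoxy)phenyl]zinc chloride F5.
- Negishi coupling of F5 with F2 (Pd(PPh3)4, THF, 65 °C, a catalyst that prefers the triflate to the chloride) should give 2'-(benzyloxy)-5'-chloro-4-ethoxy-2,6-bis(methoxymethoxy)biphenyl F6, and HCl in MeOH should remove the acetals to give 13.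

**Step 13.** Insertion into the electron-rich, doubly alkoxylated chromone may be slow, so protodeboronation of the valuable boronic acid can overtake it, and facial discrimination may be incomplete for so large an aryl group.
Fallback, from 19 back to 25, by the chalcone route with resolution:
- Vinylation of 19 with potassium vinyltrifluoroborate (Pd(OAc)2, XPhos, Cs2CO3, THF/H2O) should give 7-benzyloxy-8-(2-benzyloxy-5-ethenylphenyl)-2-(4-benzyloxyphenyl)-5-ethoxy-4H-chromen-4-one F7.
- Lemieux–Johnson cleavage (OsO4 cat., NaIO4, 2,6-lutidine, dioxane/H2O) should give 4-benzyloxy-3-(7-benzyloxy-2-(4-benzyloxyphenyl)-5-ethoxy-4-oxo-4H-chromen-8-yl)benzaldehyde F8.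
- Claisen–Schmidt condensation of F8 with 22 (KOH, EtOH, 20 °C) should give the 2'-hydroxychalcone F9, and NaOAc in EtOH at reflux should close it to the racemic flavanone F10.
- Preparative chromatography on a chiral stationary phase would give 25; the (2R) antipode F11 can be returned to the racemate with mild base.

**Step 14.** The peri ethyl ether reacts more slowly than a methyl ether, so the conditions needed to cleave it may also open ring C at the C2–O1 bond and erode the configuration, may benzylate the phloroglucinol rings on carbon, or may begin to attack the C7 methyl ether.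
Fallback, from 19 to 26, moving the ethyl cleavage to the achiral flavone stage:
- BCl3 and C6HMe5 (CH2Cl2, 0 → 20 °C) on 19 should give 8-(5-chloro-2-hydroxyphenyl)-5,7-dihydroxy-2-(4-hydroxyphenyl)-4H-chromen-4-one F12.
- BnBr (3 equiv), K2CO3 and acetone should benzylate the three non-chelated hydroxyls to give 7-benzyloxy-8-(2-benzyloxy-5-chlorophenyl)-2-(4-benzyloxyphenyl)-5-hydroxy-4H-chromen-4-one F13.
- Borylation as in step 10 should give the boronic acid F14, and conjugate addition to 24 as in step 13 the (2S)-flavanone with a free C5'' hydroxyl F15.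
- Hydrogenolysis (H2, palladium on carbon, EtOAc/THF, 20 °C) should then give 26 without any Lewis acid.

**Step 3.** Oxygen transfer to the acetylide may be incomplete, and the silyl ynol ether may hydrolyse during isolation.
Fallback, from 2 back to 6, by ester homologation:
- Oxidative esterification of 2 (I2, KOH, MeOH, 0 °C) should give methyl 2-(benzyloxy)-5-chlorobenzoate F16.
- Kowalski homologation (CH2Br2, lithium 2,2,6,6-tetramethylpiperidide, THF, −78 °C; LiN(SiMe3)2; then sec-BuLi, −78 → 20 °C) should give the same lithium ynolate 5, which is silylated with i-Pr3SiOTf to 6.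
- The alkyllithium would be kept close to stoichiometric and cold, because excess threatens the aryl chloride and the benzylic protons.

## Further compounds

F1 | step 4 | 2-(benzyloxy)-5-chlorophenol | Oc1cc(Cl)ccc1OCc1ccccc1
F2 | step 4 | 2-(benzyloxy)-5-chlorophenyl trifluoromethanesulfonate | O=S(=O)(Oc1cc(Cl)ccc1OCc1ccccc1)C(F)(F)F
F3 | step 4 | 5-ethoxybenzene-1,3-diol | CCOc1cc(O)cc(O)c1
F4 | step 4 | 1-ethoxy-3,5-bis(methoxymethoxy)benzene | CCOc1cc(OCOC)cc(OCOC)c1
F5 | step 4 | [4-ethoxy-2,6-bis(methoxymethoxy)phenyl]zinc chloride | CCOc1cc(OCOC)c([Zn]Cl)c(OCOC)c1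
F6 | step 4 | 2'-(benzyloxy)-5'-chloro-4-ethoxy-2,6-bis(methoxymethoxy)biphenyl | CCOc1cc(OCOC)c(-c2cc(Cl)ccc2OCc2ccccc2)c(OCOC)c1
F7 | step 13 | 7-benzyloxy-8-(2-benzyloxy-5-ethenylphenyl)-2-(4-benzyloxyphenyl)-5-ethoxy-4H-chromen-4-one | CCOc1cc(OCc2ccccc2)c(-c2cc(C=C)ccc2OCc2ccccc2)c2oc(-c3ccc(OCc4ccccc4)cc3)cc(=O)c12
F8 | step 13 | 4-benzyloxy-3-(7-benzyloxy-2-(4-benzyloxyphenyl)-5-ethoxy-4-oxo-4H-chromen-8-yl)benzaldehyde | CCOc1cc(OCc2ccccc2)c(-c2cc(C=O)ccc2OCc2ccccc2)c2oc(-c3ccc(OCc4ccccc4)cc3)cc(=O)c12
F9 | step 13 | (E)-1-(2-benzyloxy-6-hydroxy-4-methoxyphenyl)-3-[4-benzyloxy-3-(7-benzyloxy-2-(4-benzyloxyphenyl)-5-ethoxy-4-oxo-4H-chromen-8-yl)phenyl]prop-2-en-1-one | COc1cc(O)c(C(=O)/C=C/c2ccc(OCc3ccccc3)c(-c3c(OCc4ccccc4)cc(OCC)c4c(=O)cc(-c5ccc(OCc6ccccc6)cc5)oc34)c2)c(OCc2ccccc2)c1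
F10 | step 13 | racemic 5-benzyloxy-2-[4-benzyloxy-3-(7-benzyloxy-2-(4-benzyloxyphenyl)-5-ethoxy-4-oxo-4H-chromen-8-yl)phenyl]-7-methoxychroman-4-one | COc1cc(OCc2ccccc2)c2c(c1)OC(c1ccc(OCc3ccccc3)c(-c3c(OCc4ccccc4)cc(OCC)c4c(=O)cc(-c5ccc(OCc6ccccc6)cc5)oc34)c1)CC2=O
F11 | step 13 | (2R)-5-benzyloxy-2-[4-benzyloxy-3-(7-benzyloxy-2-(4-benzyloxyphenyl)-5-ethoxy-4-oxo-4H-chromen-8-yl)phenyl]-7-methoxychroman-4-one | COc1cc(OCc2ccccc2)c2c(c1)O[C@@H](c1ccc(OCc3ccccc3)c(-c3c(OCc4ccccc4)cc(OCC)c4c(=O)cc(-c5ccc(OCc6ccccc6)cc5)oc34)c1)CC2=O
F12 | step 14 | 8-(5-chloro-2-hydroxyphenyl)-5,7-dihydroxy-2-(4-hydroxyphenyl)-4H-chromen-4-one | O=c1cc(-c2ccc(O)cc2)oc2c(-c3cc(Cl)ccc3O)c(O)cc(O)c12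
F13 | step 14 | 7-benzyloxy-8-(2-benzyloxy-5-chlorophenyl)-2-(4-benzyloxyphenyl)-5-hydroxy-4H-chromen-4-one | O=c1cc(-c2ccc(OCc3ccccc3)cc2)oc2c(-c3cc(Cl)ccc3OCc3ccccc3)c(OCc3ccccc3)cc(O)c12
F14 | step 14 | [4-benzyloxy-3-(7-benzyloxy-2-(4-benzyloxyphenyl)-5-hydroxy-4-oxo-4H-chromen-8-yl)phenyl]boronic acid | O=c1cc(-c2ccc(OCc3ccccc3)cc2)oc2c(-c3cc(B(O)O)ccc3OCc3ccccc3)c(OCc3ccccc3)cc(O)c12
F15 | step 14 | (2S)-5-benzyloxy-2-[4-benzyloxy-3-(7-benzyloxy-2-(4-benzyloxyphenyl)-5-hydroxy-4-oxo-4H-chromen-8-yl)phenyl]-7-methoxychroman-4-one | COc1cc(OCc2ccccc2)c2c(c1)O[C@H](c1ccc(OCc3ccccc3)c(-c3c(OCc4ccccc4)cc(O)c4c(=O)cc(-c5ccc(OCc6ccccc6)cc5)oc34)c1)CC2=O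
F16 | step 3 | methyl 2-(benzyloxy)-5-chlorobenzoate | COC(=O)c1cc(Cl)ccc1OCc1ccccc1
A1 | alternative 1 | 5,7-bis(benzyloxy)-8-(2-benzyloxy-5-chlorophenyl)-2-(4-benzyloxyphenyl)-4H-chromen-4-one | O=c1cc(-c2ccc(OCc3ccccc3)cc2)oc2c(-c3cc(Cl)ccc3OCc3ccccc3)c(OCc3ccccc3)cc(OCc3ccccc3)c12
A2 | alternative 1 | 3,5-bis(benzyloxy)-2-(2-benzyloxy-5-chlorophenyl)-6-[(triphenyl-λ5-phosphanylidene)acetyl]phenyl 4-(benzyloxy)benzoate | O=C(C=P(c1ccccc1)(c1ccccc1)c1ccccc1)c1c(OCc2ccccc2)cc(OCc2ccccc2)c(-c2cc(Cl)ccc2OCc2ccccc2)c1OC(=O)c1ccc(OCc2ccccc2)cc1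
A3 | alternative 2 | (2S)-2-[4-benzyloxy-3-(5,7-bis(benzyloxy)-2-(4-benzyloxyphenyl)-4-oxo-4H-chromen-8-yl)phenyl]-5,7-dimethoxychroman-4-one | COc1cc(OC)c2c(c1)O[C@H](c1ccc(OCc3ccccc3)c(-c3c(OCc4ccccc4)cc(OCc4ccccc4)c4c(=O)cc(-c5ccc(OCc6ccccc6)cc5)oc34)c1)CC2=O
A4 | alternative 2 | (3S)-3-[4-benzyloxy-3-(5,7-bis(benzyloxy)-2-(4-benzyloxyphenyl)-4-oxo-4H-chromen-8-yl)phenyl]-3-(3,5-dimethoxyphenoxy)propanoic acid | COc1cc(OC)cc(O[C@@H](CC(=O)O)c2ccc(OCc3ccccc3)c(-c3c(OCc4ccccc4)cc(OCc4ccccc4)c4c(=O)cc(-c5ccc(OCc6ccccc6)cc5)oc34)c2)c1
A5 | alternative 3 | 4-benzyloxy-3-[5-benzyloxy-2-(4-benzyloxyphenyl)-7-hydroxy-4-oxo-4H-chromen-8-yl]benzaldehyde | O=Cc1ccc(OCc2ccccc2)c(-c2c(O)cc(OCc3ccccc3)c3c(=O)cc(-c4ccc(OCc5ccccc5)cc4)oc23)c1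
A6 | alternative 3 | 4-benzyloxy-3-(4-benzyloxy-2,6-dihydroxy-3-iodophenyl)benzaldehyde | O=Cc1ccc(OCc2ccccc2)c(-c2c(O)cc(OCc3ccccc3)c(I)c2O)c1
A7 | alternative 3 | 1-(benzyloxy)-4-ethynylbenzene | C#Cc1ccc(OCc2ccccc2)cc1
A8 | alternative 3 | 4-benzyloxy-3-{4-benzyloxy-3-[3-(4-benzyloxyphenyl)prop-2-ynoyl]-2,6-dihydroxyphenyl}benzaldehyde | O=Cc1ccc(OCc2ccccc2)c(-c2c(O)cc(OCc3ccccc3)c(C(=O)C#Cc3ccc(OCc4ccccc4)cc3)c2O)c1
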